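The target is treated as its naphthazarin tautomer, in which ring A (C1–C4, C4a, C8a) is a 2-substituted 1,4-benzoquinone and ring B (C5–C8, oxygen on C5 and C8) is what a 1,4-dioxygenated butadiene would deliver. Ring B is therefore cut off at C4a–C5 and C8–C8a. One operation builds the whole second ring in its final oxidation state: Diels–Alder addition of (E,E)-1,4-diacetoxybutadiene to the brominated double bond of a bromoquinone, followed in the same flask by loss of HBr and dehydrogenation. The dienophile is 2-bromo-1,4-benzoquinone carrying at C5 the complete (R)-configured ester side chain, made from a bromodimethoxyarene.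

Key step: step 6

Remark: positions in 11–14 follow naphthalene-1,4-dione numbering (ring A: C1–C4, C4a, C8a; ring B: C5–C8); the side-chain centre is (R) in every compound (O > ring carbon > CH2 > H), and diene 10 is taken as a purchasable reagent.

Step 1
Reactants: 1 4-methylpent-3-enoic acid
Product: 2 N-methoxy-N,4-dimethylpent-3-enamide
Conditions: CDI, CH2Cl2, 0 °C → rt; then MeNH(OMe)·HCl, rt
Reagents that add atoms: N,O-dimethylhydroxylamine hydrochloride, CNOC.Cl
Why: Weinreb amide formation through the acyl imidazolide, a neutral activation that should leave the β,γ-double bond where it is.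

Step 2
Reactants: 3 1,4-dibromo-2,5-dimethoxybenzene; 2 N-methoxy-N,4-dimethylpent-3-enamide
Product: 5 1-(4-bromo-2,5-dimethoxyphenyl)-4-methylpent-3-en-1-one, via the aryllithium 4 (not isolated)
Conditions: n-BuLi (1.0 equiv), THF, −78 °C; then 2, −78 °C; 1 M HCl quench at −78 °C
Reagents that add atoms: none
Why: A single bromine–lithium exchange on the symmetrical dibromide followed by Weinreb ketone synthesis, in which the N-methoxy-N-methylamide should stop the addition at the ketone level and the cold acidic quench should prevent base-mediated migration of the double bond into conjugation.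

Step 3
Reactants: 5 1-(4-bromo-2,5-dimethoxyphenyl)-4-methylpent-3-en-1-one
Product: 6 (1R)-1-(4-bromo-2,5-dimethoxyphenyl)-4-methylpent-3-en-1-ol
Conditions: (+)-Ipc2BCl [from (−)-α-pinene] (1.5 equiv), THF, −25 °C; then CH3CHO, 0 °C → rt; aqueous work-up
Reagents that add atoms: none
Why: Brown asymmetric reduction with B-chlorodiisopinocampheylborane, in which hydride passes from an isopinocampheyl group through a six-membered boat-like transition state with the aryl group in the less hindered position, so that the (+)-reagent should give the (R)-alcohol; the reagent does not hydroborate the alkene.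

Step 4
Reactants: 6 (1R)-1-(4-bromo-2,5-dimethoxyphenyl)-4-methylpent-3-en-1-ol; 7 3,4-dimethylpent-3-enoic acid
Product: 8 (1R)-1-(4-bromo-2,5-dimethoxyphenyl)-4-methylpent-3-en-1-yl 3,4-dimethylpent-3-enoate
Conditions: DCC, DMAP (0.1 equiv), CH2Cl2, 0 °C → rt
Reagents that add atoms: none
Why: Steglich esterification acylates the oxygen without touching the C–O bond of the stereocentre, so (R) is retained, and the low DMAP loading at 0 °C should keep the β,γ-double bond of the acyl group in place.

Step 5
Reactants: 8 (1R)-1-(4-bromo-2,5-dimethoxyphenyl)-4-methylpent-3-en-1-yl 3,4-dimethylpent-3-enoate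
Product: 9 2-bromo-5-[(1R)-1-(3,4-dimethylpent-3-enoyloxy)-4-methylpent-3-en-1-yl]cyclohexa-2,5-diene-1,4-dione
Conditions: (NH4)2Ce(NO3)6 (2.5 equiv), MeCN/H2O, 0 °C
Reagents that add atoms: water, O
Why: Oxidative demethylation of a para-dimethoxyarene by tetravalent cerium (two one-electron oxidations, water adding at the ring carbons and methanol leaving), which should be much faster than oxidation of the isolated alkenes and leaves the ester, the bromine and the stereocentre untouched.

Step 6
Reactants: 9 2-bromo-5-[(1R)-1-(3,4-dimethylpent-3-enoyloxy)-4-methylpent-3-en-1-yl]cyclohexa-2,5-diene-1,4-dione; 10 (1E,3E)-buta-1,3-diene-1,4-diyl diacetate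
Product: 13 5,8-diacetoxy-2-[(1R)-1-(3,4-dimethylpent-3-enoyloxy)-4-methylpent-3-en-1-yl]naphthalene-1,4-dione, via the bromo cycloadduct 11 (not isolated), via the 5,8-dihydroquinone 12 (not isolated)
Conditions: 10 (2.5 equiv), activated MnO2 (10 equiv), propylene oxide (5 equiv), PhMe, 80 °C, sealed tube, dark
Reagents that add atoms: none
Why: The s-cis E,E-diene 10 and the bromine-bearing double bond of 9 combine in a concerted suprafacial [4+2] cycloaddition that forms C4a–C5 and C8–C8a and gives the cis-fused endo adduct 11; its C8a hydrogen is alpha to the C1 carbonyl and next to the C4a bromine, so HBr is lost through the enol and trapped irreversibly by the epoxide to give 12, and MnO2 then removes the doubly allylic hydrogens at C5 and C8 to leave the benzenoid ring. The closest known reaction type is the Diels–Alder addition of halobenzoquinones to 1-acetoxy- or 1-silyloxybutadienes with dehydrohalogenation and oxidation to juglone derivatives, combined with one-flask Diels–Alder/MnO2 aromatization of quinone adducts. Ring B, the only ring closed, is a six-membered carbocycle formed by intermolecular cycloaddition, both new bonds arising in the same step. No new stereocentre survives: the four sp3 centres of 11 (C4a, C5, C8, C8a) are all flattened on the way to 13, and the (R) centre of the side chain is a bystander. The step needs site selectivity for the brominated double bond over the one bearing the side chain, which bromine should secure by lowering the LUMO at its own double bond while the branched acyloxyalkyl group shields the other; orientation is no issue because 10 is symmetric end to end. It also needs aromatization by dehydrogenation and not by 1,4-loss of acetic acid, which is why no base is present, HBr is removed by a neutral trap, and the oxidant is in the flask from the start.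

Step 7
Reactants: 13 5,8-diacetoxy-2-[(1R)-1-(3,4-dimethylpent-3-enoyloxy)-4-methylpent-3-en-1-yl]naphthalene-1,4-dione
Product: 14 5,8-dihydroxy-2-[(1R)-1-(3,4-dimethylpent-3-enoyloxy)-4-methylpent-3-en-1-yl]naphthalene-1,4-dione (target)
Conditions: NaHCO3 (3 equiv), MeOH/THF, 0 °C → rt, Ar, dark
Reagents that add atoms: none
Why: Bicarbonate-buffered methanolysis (transesterification) should cleave the two peri aryl acetates, which are activated esters of an acidic quinonoid phenol, far faster than the hindered secondary alkyl ester; no amine is present that could add to the quinone, and the stereocentre is not involved.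

Compound list
1 | 4-methylpent-3-enoic acid | CC(C)=CCC(=O)O | starting material
2 | N-methoxy-N,4-dimethylpent-3-enamide | CON(C)C(=O)CC=C(C)C | intermediate
3 | 1,4-dibromo-2,5-dimethoxybenzene | COc1cc(Br)c(OC)cc1Br | starting material
4 | (4-bromo-2,5-dimethoxyphenyl)lithium | [Li]c1cc(OC)c(Br)cc1OC | intermediate (not isolated)
5 | 1-(4-bromo-2,5-dimethoxyphenyl)-4-methylpent-3-en-1-one | CC(C)=CCC(=O)c1cc(OC)c(Br)cc1OC | intermediate
6 | (1R)-1-(4-bromo-2,5-dimethoxyphenyl)-4-methylpent-3-en-1-ol | CC(C)=CC[C@@H](O)c1cc(OC)c(Br)cc1OC | intermediate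
7 | 3,4-dimethylpent-3-enoic acid | CC(C)=C(C)CC(=O)O | starting material
8 | (1R)-1-(4-bromo-2,5-dimethoxyphenyl)-4-methylpent-3-en-1-yl 3,4-dimethylpent-3-enoate | CC(C)=CC[C@@H](OC(=O)CC(C)=C(C)C)c1cc(OC)c(Br)cc1OC | intermediate
9 | 2-bromo-5-[(1R)-1-(3,4-dimethylpent-3-enoyloxy)-4-methylpent-3-en-1-yl]cyclohexa-2,5-diene-1,4-dione | CC(C)=CC[C@@H](OC(=O)CC(C)=C(C)C)C1=CC(=O)C(Br)=CC1=O | intermediate
10 | (1E,3E)-buta-1,3-diene-1,4-diyl diacetate | CC(=O)O/C=C/C=C/OC(C)=O | starting material
11 | 4a-bromo-5,8-diacetoxy-2-[(1R)-1-(3,4-dimethylpent-3-enoyloxy)-4-methylpent-3-en-1-yl]-4a,5,8,8a-tetrahydronaphthalene-1,4-dione, cis-fused endo adduct with both acetoxy groups trans to Br and H8a (one of the two facial diastereomers drawn; both should form) | CC(C)=CC[C@@H](OC(=O)CC(C)=C(C)C)C1=CC(=O)[C@]2(Br)[C@H](OC(C)=O)C=C[C@H](OC(C)=O)[C@@H]2C1=O | intermediate (not isolated)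
12 | cis-5,8-diacetoxy-2-[(1R)-1-(3,4-dimethylpent-3-enoyloxy)-4-methylpent-3-en-1-yl]-5,8-dihydronaphthalene-1,4-dione (matching facial diastereomer drawn) | CC(C)=CC[C@@H](OC(=O)CC(C)=C(C)C)C1=CC(=O)C2=C(C1=O)[C@@H](OC(C)=O)C=C[C@H]2OC(C)=O | intermediate (not isolated)
13 | 5,8-diacetoxy-2-[(1R)-1-(3,4-dimethylpent-3-enoyloxy)-4-methylpent-3-en-1-yl]naphthalene-1,4-dione | CC(C)=CC[C@@H](OC(=O)CC(C)=C(C)C)C1=CC(=O)c2c(OC(C)=O)ccc(OC(C)=O)c2C1=O | intermediate
14 | 5,8-dihydroxy-2-[(1R)-1-(3,4-dimethylpent-3-enoyloxy)-4-methylpent-3-en-1-yl]naphthalene-1,4-dione | CC(C)=CC[C@@H](OC(=O)CC(C)=C(C)C)C1=CC(=O)c2c(O)ccc(O)c2C1=O | target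

Total step count: 7
Longest linear sequence: 7 steps (1 → 2 → 5 → 6 → 8 → 9 → 13 → 14)

Steps most likely to fail

Step 6. Aromatization may take the wrong course: 1,4-loss of acetic acid at the dihydro stage could outrun dehydrogenation and strip one ring oxygen. The weakly donating diene may also add so slowly that the quinone decays or reacts at the side-chain double bond. The fallback sets out from 8 and comes back at 14, using a diene that already carries both oxygens at the carbonyl level, so that neither bromine nor an oxidant is needed. Radical debromination of 8 (n-Bu3SnH, AIBN, PhH, 80 °C) should give (1R)-1-(2,5-dimethoxyphenyl)-4-methylpent-3-en-1-yl 3,4-dimethylpent-3-enoate F1. Oxidative demethylation as in step 5 [(NH4)2Ce(NO3)6, MeCN/H2O, 0 °C] should give 2-[(1R)-1-(3,4-dimethylpent-3-enoyloxy)-4-methylpent-3-en-1-yl]cyclohexa-2,5-diene-1,4-dione F2. Cycloaddition of F2 at its unsubstituted double bond with 2,5-bis(trimethylsilyloxy)furan F3 (from succinic anhydride, Me3SiCl, Et3N, ZnCl2, MeCN) in CH2Cl2 at −78 °C → rt should give the oxygen-bridged bis(trimethylsilyloxy) cycloadduct F4. Dilute HCl/THF work-up should open the bridge of F4 with loss of both silyl groups to a tetraone, and enolization of its two ring-fusion hydrogens gives 14 directly. Because the two naphthazarin tautomers interconvert, addition at the unsubstituted double bond leads to the same compound as the main route.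

Step 7. Methanolysis may not stop at the aryl acetates: the side-chain ester could be cleaved, or methanol could add to the electron-poor quinone before the second acetate has gone. The fallback sets out from 13 and comes back at 14 by abandoning selectivity. Full saponification (1 M NaOH, MeOH/H2O, 0 °C → rt, Ar; then dilute HCl) should give 5,8-dihydroxy-2-[(1R)-1-hydroxy-4-methylpent-3-en-1-yl]naphthalene-1,4-dione F5. Its two phenols are locked in hydrogen bonds to the quinone carbonyls, so Steglich esterification with 7 (DCC, DMAP, CH2Cl2, 0 °C) should acylate only the side-chain hydroxyl and give 14.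

Step 2. Proton transfer may win over addition: aryllithium 4 could deprotonate the doubly activated CH2 of 2, and the β,γ-double bond of 5 could slip into conjugation on work-up. The fallback sets out from 3 and comes back at 6, bypassing steps 2 and 3 and never forming the ketone. Aryllithium 4, made as in step 2, is quenched with DMF to give 4-bromo-2,5-dimethoxybenzaldehyde F6. Brown allylboration with the B-allyldiisopinocampheylborane of the (−)-α-pinene series [from (+)-Ipc2BOMe and allylMgBr, Et2O, −78 °C; ethanolamine work-up] delivers the allyl group through a chair-like six-membered transition state under control of the isopinocampheyl groups. This should give (1R)-1-(4-bromo-2,5-dimethoxyphenyl)but-3-en-1-ol F7. Cross-metathesis of F7 with 2-methylbut-2-ene [second-generation Grubbs catalyst, RuCl2(=CHPh)(H2IMes)(PCy3), CH2Cl2, 40 °C] exchanges the terminal CH2 for CMe2 and gives 6.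

Further compounds
F1 | step 6 | (1R)-1-(2,5-dimethoxyphenyl)-4-methylpent-3-en-1-yl 3,4-dimethylpent-3-enoate | CC(C)=CC[C@@H](OC(=O)CC(C)=C(C)C)c1cc(OC)ccc1OC
F2 | step 6 | 2-[(1R)-1-(3,4-dimethylpent-3-enoyloxy)-4-methylpent-3-en-1-yl]cyclohexa-2,5-diene-1,4-dione | CC(C)=CC[C@@H](OC(=O)CC(C)=C(C)C)C1=CC(=O)C=CC1=O
F3 | step 6 | 2,5-bis(trimethylsilyloxy)furan | C[Si](C)(C)Oc1ccc(O[Si](C)(C)C)o1
F4 | step 6 | oxygen-bridged bis(trimethylsilyloxy) cycloadduct of F2 and F3 (stereoisomer mixture at the four ring sp3 centres, not isolated; only the side-chain centre is specified) | CC(C)=CC[C@@H](OC(=O)CC(C)=C(C)C)C1=CC(=O)C2C(C1=O)C1(O[Si](C)(C)C)C=CC2(O[Si](C)(C)C)O1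
F5 | step 7 | 5,8-dihydroxy-2-[(1R)-1-hydroxy-4-methylpent-3-en-1-yl]naphthalene-1,4-dione | CC(C)=CC[C@@H](O)C1=CC(=O)c2c(O)ccc(O)c2C1=O
F6 | step 2 | 4-bromo-2,5-dimethoxybenzaldehyde | COc1cc(Br)c(OC)cc1C=O
F7 | step 2 | (1R)-1-(4-bromo-2,5-dimethoxyphenyl)but-3-en-1-ol | C=CC[C@@H](O)c1cc(OC)c(Br)cc1OC
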